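**Strategy.** Ring B (C5–C10) holds a tertiary α-ketol ester, C7(=O)–C8(OAc)(CH3), next to the spiro ether carbon C9. This is the retron of an α-ketol rearrangement, so the crowded C8–C9 bond is disconnected. The precursor is a B-nor hydrindane: a cyclopentane C5–C6–C7–C9–C10 with 7α-OH and a 7β-acetyl group (C8, C17), the spiro bis-ether already in place. Base shifts C9 from C7 to the acetyl carbon. This single operation enlarges the ring to ring B, joins two fully substituted carbons, sets C8 and puts the ketone at C7. The precursor comes from (−)-sclareol by olefin ozonolysis, aldol reclosure and α-face dihydroxylation; Sharpless epoxidation sets C13.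

Key step: step 12

Remark on numbering: labdane numbering is kept for every compound. In the B-nor compounds 11–14 the five-membered ring is C5–C6–C7–C9–C10, and C8 (carbonyl) with C17 (methyl) forms the acetyl group on C7. The α face is that of H5 and the β face is that of the C10 methyl (C20). The carbon added in step 4 is C14 and the one added in step 6 is C15.

Step 1
Reactants: 1 (−)-sclareol
Product: 2 8α-hydroxy-14,15-dinorlabdan-13-one
Conditions: OsO4 (2 mol %), NaIO4 (4 equiv), THF–H2O, rt
Reagents that add atoms: none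
Why: Lemieux–Johnson oxidation: osmylation of the only alkene and double periodate cleavage of the 13,14,15-trioxygenated chain in the same flask excise C14 and C15 and leave the C13 methyl ketone, while the isolated tertiary 8α-OH and C5, C9, C10 are untouched.

Step 2
Reactants: 2 8α-hydroxy-14,15-dinorlabdan-13-one
Product: 3 14,15-dinorlabd-8(9)-en-13-one
Conditions: PPh3, I2, CH2Cl2, rt
Reagents that add atoms: none
Why: Dehydration of the tertiary alcohol through its alkoxyphosphonium iodide is E1-like and the HI released equilibrates the olefin isomers, so the most substituted Δ8(9) alkene should prevail, which deliberately erases C8 and C9 for later reconstruction.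

Step 3
Reactants: 3 14,15-dinorlabd-8(9)-en-13-one
Product: 4 14,15-dinorlabda-8(9),13(16)-dien-13-yl trifluoromethanesulfonate
Conditions: LiN(iPr)2, THF, −78 °C; then PhNTf2, −78 → 0 °C
Reagents that add atoms: N-phenylbis(trifluoromethanesulfonimide), O=S(=O)(N(c1ccccc1)S(=O)(=O)C(F)(F)F)C(F)(F)F
Why: Kinetic enolisation with the hindered amide removes a proton from the methyl group (C16) rather than from C12, and O-sulfonylation of this enolate (enol triflate synthesis) fixes the terminal 13(16)-olefin.

Step 4
Reactants: 4 14,15-dinorlabda-8(9),13(16)-dien-13-yl trifluoromethanesulfonate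
Product: 5 15-norlabda-8(9),13(16)-dien-14-ol
Conditions: Bu3SnCH2OH, Pd(PPh3)4 (5 mol %), LiCl, 1,4-dioxane, 90 °C
Reagents that add atoms: (tributylstannyl)methanol, CCCC[Sn](CCCC)(CCCC)CO
Why: Stille coupling of the vinyl triflate with the hydroxymethylstannane, with chloride assisting transmetalation, installs C14 as CH2OH and gives the 2-substituted allylic alcohol needed for reagent-controlled epoxidation.

Step 5
Reactants: 5 15-norlabda-8(9),13(16)-dien-14-ol
Product: 6 (13S)-13,16-epoxy-15-norlabd-8(9)-en-14-ol
Conditions: Ti(OiPr)4 (10 mol %), L-(+)-diethyl tartrate (12 mol %), t-BuOOH, 4 Å MS, CH2Cl2, −20 °C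
Reagents that add atoms: tert-butyl hydroperoxide, CC(C)(C)OO
Why: Sharpless asymmetric epoxidation: only the allylic alcohol binds to titanium, so the Δ8(9) olefin is spared, and the L-(+)-tartrate ligand, which turns 2-alkylallyl alcohols into (S)-2-alkylglycidols, sets C13 as S under reagent control.

Step 6
Reactants: 6 (13S)-13,16-epoxy-15-norlabd-8(9)-en-14-ol
Product: 8 (13S)-13,16-epoxylabd-8(9)-en-14-yne, via epoxy aldehyde 7 (not isolated)
Conditions: 2,2,6,6-tetramethylpiperidin-1-oxyl (10 mol %), PhI(OAc)2, CH2Cl2, rt; then MeOH, K2CO3, MeC(O)C(N2)P(O)(OMe)2, 0 °C → rt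
Reagents that add atoms: dimethyl (1-diazo-2-oxopropyl)phosphonate, CC(=O)C(=[N+]=[N-])P(=O)(OC)OC
Why: Oxoammonium oxidation of the primary alcohol followed by Seyferth–Gilbert homologation with the Ohira–Bestmann reagent converts CH2OH into the ethynyl group C14≡C15, and C13, being quaternary, cannot epimerise (its descriptor changes only through CIP priorities).

Step 7
Reactants: 8 (13S)-13,16-epoxylabd-8(9)-en-14-yne
Product: 10 (13S)-13,16-epoxy-8,9-secolabd-14-yne-8,9-dione, via ozonide 9 (not isolated)
Conditions: O3, CH2Cl2, −78 °C (Sudan Red 7B end point); then Me2S, −78 °C → rt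
Reagents that add atoms: ozone, [O-][O+]=O
Why: Ozonolysis (Criegee mechanism) is selective for the electron-rich tetrasubstituted olefin over the much less reactive terminal alkyne when ozone is dosed to an indicator end point, and reduction of the ozonide opens ring B to the 1,6-diketone.

Step 8
Reactants: 10 (13S)-13,16-epoxy-8,9-secolabd-14-yne-8,9-dione
Product: 11 B-nor enone (7-acetyl-Δ7(9) cyclopentene, side chain on C9)
Conditions: KOt-Bu (0.3 equiv), t-BuOH–THF, rt → 40 °C
Reagents that add atoms: none
Why: Intramolecular aldol condensation of the 1,6-diketone: only attack of the C7 enolate on the C9 ketone gives a five-membered ring (5-enolexo-exo-trig, the alternatives being seven-membered and C10 having no hydrogen), dehydration gives the conjugated 1-acetylcyclopentene, and the poorly nucleophilic tert-butoxide should spare the oxirane.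

Step 9
Reactants: 11 B-nor enone
Product: 12 B-nor 7α,9α-dihydroxy-7β-acetyl compound
Conditions: OsO4 (10 mol %), N-methylmorpholine N-oxide, MeSO2NH2, acetone–H2O, rt
Reagents that add atoms: osmium tetroxide, O=[Os](=O)(=O)=O; N-methylmorpholine N-oxide, C[N+]1([O-])CCOCC1; water, O
Why: Upjohn syn-dihydroxylation takes place on the α face, opposite the angular C20 methyl as in steroid ring D olefins, and so sets 9α-OH/9β-C11 and 7α-OH/7β-acetyl in one step, the alkyne and oxirane being much less reactive towards OsO4.

Step 10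
Reactants: 12 B-nor 7α,9α-dihydroxy-7β-acetyl compound
Product: 13 B-nor (13R)-9α,13-epoxy-7α,16-dihydroxy-14-yne (spiro tetrahydrofuran alkynol)
Conditions: camphor-10-sulfonic acid (10 mol %), CH2Cl2, −20 → 0 °C
Reagents that add atoms: none
Why: Acid-catalysed 5-exo-tet opening of the 2,2-disubstituted oxirane by the 9α-hydroxyl occurs at the tertiary propargylic carbon with inversion, so the (13S)-oxirane becomes the (13R)-ether, the spiro tetrahydrofuran forms and C16–OH is freed, the six-membered alternative through the hydrogen-bonded 7-OH being slower.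

Step 11
Reactants: 13 spiro tetrahydrofuran alkynol
Product: 14 B-nor (13R)-9α,13;15,16-diepoxy-7α-hydroxy-7β-acetyl-14-ene (rearrangement precursor)
Conditions: Mo(CO)6 (25 mol %), Et3N–Et2O, hν 350 nm (catalyst preformed); then 13, rt, dark
Reagents that add atoms: none
Why: Alkynol cycloisomerisation through a molybdenum vinylidene: the C16 hydroxyl adds to the carbene carbon C15 (endo mode) of this 3-butyn-1-ol unit to give the 2,3-dihydrofuran under mildly basic conditions that leave the ketol and the propargylic ether intact.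

Step 12
Reactants: 14 B-nor 7α-hydroxy-7β-acetyl spiro bis-ether
Product: 15 8β-hydroxy-9α,13R;15,16-diepoxylabd-14-en-7-one
Conditions: KOH, MeOH, 0 °C → rt, Ar; pH 7 buffer quench
Reagents that add atoms: none
Why: Reversible deprotonation of the 7α-OH gives an alkoxide whose C7–C9 σ bond migrates to the acetyl carbon C8 while C7 becomes the ketone (α-ketol or acyloin rearrangement), and proton transfer gives the 8-hydroxy-7-ketone. The closest known reaction is the base-induced D-homoannulation of 17-hydroxy-20-oxo steroids, that is 1-acetylcyclopentanol to 2-hydroxy-2-methylcyclohexanone, driven here by relief of cyclopentane and trans-hydrindane strain. No ring is closed by cyclisation: ring B arises by one-carbon enlargement (five to six) through a suprafacial 1,2-shift with retention at the migrating C9, so the 9α-ether stays as set in step 9. C8 is controlled by the transoid alkoxide/carbonyl conformation preferred by a weakly coordinating potassium alkoxide, which also turns C17 away from the β-face methyl C20, so that C9 bonds to the face of C8=O that leaves O8 axial (β) and C17 equatorial (α). The step needs migration of C9 and not of C6, and the 7β-acetyl configuration secures this, because insertion of a β-placed C8 between C7 and C9 passes through a chair-like six-membered array in the trans-fused frame whereas insertion between C6 and C7 would need a boat, and the ether oxygen on C9 helps it to carry the migrating electron pair. The etherified O9 and the lack of hydrogen at C7 and C8 rule out retro-aldol and β-elimination, the enol ether is inert to base, and low temperature with an early quench guards against a slower onward methyl shift.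

Step 13
Reactants: 15 8β-hydroxy-9α,13R;15,16-diepoxylabd-14-en-7-one
Product: 16 8β-acetoxy-9α,13R;15,16-diepoxylabd-14-en-7-one (target)
Conditions: Ac2O, 4-dimethylaminopyridine, Et3N, CH2Cl2, 40 °C
Reagents that add atoms: acetic anhydride, CC(=O)OC(C)=O
Why: Nucleophilic catalysis by 4-dimethylaminopyridine (Steglich-type acylation) esterifies the hindered axial tertiary 8β-OH under basic conditions that the acid-labile enol ether tolerates, without touching any stereocentre.

**Compound list**

1 | (−)-sclareol, (13R)-labd-14-ene-8α,13-diol | C[C@@]1(O)CC[C@H]2C(C)(C)CCC[C@]2(C)[C@H]1CC[C@@](C)(O)C=C | starting material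
2 | 8α-hydroxy-14,15-dinorlabdan-13-one | C[C@@]1(O)CC[C@H]2C(C)(C)CCC[C@]2(C)[C@H]1CCC(C)=O | intermediate
3 | 14,15-dinorlabd-8(9)-en-13-one (5α-H, 10β-CH3) | CC1=C(CCC(C)=O)[C@@]2(C)CCCC(C)(C)[C@@H]2CC1 | intermediate
4 | 14,15-dinorlabda-8(9),13(16)-dien-13-yl trifluoromethanesulfonate | CC1=C(CCC(=C)OS(=O)(=O)C(F)(F)F)[C@@]2(C)CCCC(C)(C)[C@@H]2CC1 | intermediate
5 | 15-norlabda-8(9),13(16)-dien-14-ol | CC1=C(CCC(=C)CO)[C@@]2(C)CCCC(C)(C)[C@@H]2CC1 | intermediate
6 | (13S)-13,16-epoxy-15-norlabd-8(9)-en-14-ol | CC1=C(CC[C@@]3(CO3)CO)[C@@]2(C)CCCC(C)(C)[C@@H]2CC1 | intermediate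
7 | (13R)-13,16-epoxy-15-norlabd-8(9)-en-14-al (epoxy aldehyde, not isolated) | CC1=C(CC[C@@]3(CO3)C=O)[C@@]2(C)CCCC(C)(C)[C@@H]2CC1 | intermediate
8 | (13S)-13,16-epoxylabd-8(9)-en-14-yne | CC1=C(CC[C@@]3(CO3)C#C)[C@@]2(C)CCCC(C)(C)[C@@H]2CC1 | intermediate
9 | 8,9-ozonide of 8 (1,2,4-trioxolane bridging C8 and C9, the two acetal carbons undefined, not isolated) | CC12CC[C@H]3C(C)(C)CCC[C@]3(C)C(CC[C@@]4(CO4)C#C)(OO1)O2 | intermediate
10 | (13S)-13,16-epoxy-8,9-secolabd-14-yne-8,9-dione | CC(=O)CC[C@H]1C(C)(C)CCC[C@]1(C)C(=O)CC[C@@]2(CO2)C#C | intermediate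
11 | B-nor enone: trans-fused hydrindene, C7=C9, acetyl on C7, 2-[(S)-2-ethynyloxiran-2-yl]ethyl on C9 | CC(=O)C1=C(CC[C@@]2(CO2)C#C)[C@@]3(C)CCCC(C)(C)[C@@H]3C1 | intermediate
12 | B-nor 7α,9α-diol: 7β-acetyl, 9β side chain with (13S)-ethynyloxirane | CC(=O)[C@@]1(O)C[C@H]2C(C)(C)CCC[C@]2(C)[C@@]1(O)CC[C@@]3(CO3)C#C | intermediate
13 | B-nor spiro tetrahydrofuran: 9α,13-epoxy, (13R)-ethynyl and hydroxymethyl on C13, 7α-OH, 7β-acetyl | CC(=O)[C@@]1(O)C[C@H]2C(C)(C)CCC[C@]2(C)[C@@]13CC[C@](CO)(C#C)O3 | intermediate
14 | B-nor (13R)-9α,13;15,16-diepoxy-14-ene with 7α-OH and 7β-acetyl | CC(=O)[C@@]1(O)C[C@H]2C(C)(C)CCC[C@]2(C)[C@@]13CC[C@]4(C=COC4)O3 | intermediate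
15 | 8β-hydroxy-9α,13R;15,16-diepoxylabd-14-en-7-one (8α-CH3) | C[C@]1(O)C(=O)C[C@H]2C(C)(C)CCC[C@]2(C)[C@@]13CC[C@]4(C=COC4)O3 | intermediate
16 | (5S,8R,9S,10S,13R)-8β-acetoxy-9α,13;15,16-diepoxylabd-14-en-7-one | CC(=O)O[C@@]1(C)C(=O)C[C@H]2C(C)(C)CCC[C@]2(C)[C@@]12CC[C@]1(C=COC1)O2 | target

**Step count**

Total steps: 13. Longest linear sequence: 13 (linear route from 1).

**Steps most likely to fail**

Step 12 (key step). Competing migration of C6, or slow equilibration by an onward methyl shift under reversible basic conditions, could erode regiocontrol. Incomplete conversion is also possible.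
- The fallback moves the ring enlargement ahead of the enol ether and changes the activation from anionic to Lewis acidic. It sets out from 13.
- Both hydroxyls are silylated (Me3SiOTf, 2,6-lutidine, CH2Cl2) to the bis(trimethylsilyl) ether F1.
- The bulky, non-chelating methylaluminium bis(4-bromo-2,6-di-tert-butylphenoxide) (CH2Cl2, −78 °C) binds only the acetyl oxygen. It induces the same 1,2-shift of C9, made irreversible by silyl transfer, to give the ring-enlarged 8β-silyloxy 7-ketone F2.
- Bu4NF buffered with acetic acid gives the ring-enlarged alkynol ketol F3.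
- Cycloisomerisation with Mo(CO)6/Et3N, as in step 11, brings the route back at 15.

Step 9. Osmylation of the electron-poor, tetrasubstituted and neopentyl-flanked olefin, or hydrolysis of its osmate ester, may be too slow.
- The fallback sets out from 11.
- Luche reduction (NaBH4, CeCl3·7H2O, MeOH, −40 °C) gives the allylic alcohol F4 (C8 epimers, of no consequence).
- The now electron-rich olefin of F4 is dihydroxylated from the α face (OsO4, N-methylmorpholine N-oxide) to the triol F5.
- Oxidation of the only secondary alcohol (Dess–Martin periodinane, NaHCO3, CH2Cl2) returns to 12.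

Step 8. Closure onto the hindered C9 ketone may need forcing base, under which nucleophilic opening or base-induced isomerisation of the oxirane would compete.
- The fallback makes the oxirane only after the ring contraction. It sets out from 5.
- Acetylation (Ac2O, pyridine) gives the allylic acetate F6.
- Titrated ozonolysis attacks the tetrasubstituted olefin in preference to the acetoxy-deactivated 1,1-disubstituted one, giving the ozonide F7. Me2S reduces it to the diketone acetate F8.
- KOH in hot MeOH effects the aldol condensation and cleaves the acetate to give the B-nor enone allylic alcohol F9.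
- Sharpless epoxidation with L-(+)-diethyl tartrate gives the epoxy alcohol F10.
- Oxidation as in step 6 gives the epoxy aldehyde F11, and the Ohira–Bestmann reagent brings the route back at 11.

**Further compounds**

F1 | step 12 | bis(trimethylsilyl) ether of 13 | CC(=O)[C@@]1(O[Si](C)(C)C)C[C@H]2C(C)(C)CCC[C@]2(C)[C@@]13CC[C@](CO[Si](C)(C)C)(C#C)O3
F2 | step 12 | ring-enlarged 8β-trimethylsilyloxy 7-ketone, 16-O-trimethylsilyl, 14-yne | C[C@]1(O[Si](C)(C)C)C(=O)C[C@H]2C(C)(C)CCC[C@]2(C)[C@@]13CC[C@](CO[Si](C)(C)C)(C#C)O3
F3 | step 12 | (13R)-9α,13-epoxy-8β,16-dihydroxylabd-14-yn-7-one | C[C@]1(O)C(=O)C[C@H]2C(C)(C)CCC[C@]2(C)[C@@]13CC[C@](CO)(C#C)O3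
F4 | step 9 | B-nor allylic alcohol from 11 (C8 epimers) | CC(O)C1=C(CC[C@@]2(CO2)C#C)[C@@]3(C)CCCC(C)(C)[C@@H]3C1
F5 | step 9 | B-nor 7α,8,9α-triol (C8 epimers) | CC(O)[C@@]1(O)C[C@H]2C(C)(C)CCC[C@]2(C)[C@@]1(O)CC[C@@]3(CO3)C#C
F6 | step 8 | 15-norlabda-8(9),13(16)-dien-14-yl acetate | CC1=C(CCC(=C)COC(C)=O)[C@@]2(C)CCCC(C)(C)[C@@H]2CC1
F7 | step 8 | 8,9-ozonide of F6 (acetal carbons undefined) | CC12CC[C@H]3C(C)(C)CCC[C@]3(C)C(CCC(=C)COC(C)=O)(OO1)O2
F8 | step 8 | 8,9-dioxo-8,9-seco-15-norlabd-13(16)-en-14-yl acetate | CC(=O)CC[C@H]1C(C)(C)CCC[C@]1(C)C(=O)CCC(=C)COC(C)=O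
F9 | step 8 | B-nor enone with 3-(hydroxymethyl)but-3-enyl chain on C9 | CC(=O)C1=C(CCC(=C)CO)[C@@]2(C)CCCC(C)(C)[C@@H]2C1
F10 | step 8 | B-nor enone (13S)-epoxy alcohol | CC(=O)C1=C(CC[C@@]2(CO2)CO)[C@@]3(C)CCCC(C)(C)[C@@H]3C1
F11 | step 8 | B-nor enone (13R)-epoxy aldehyde | CC(=O)C1=C(CC[C@@]2(CO2)C=O)[C@@]3(C)CCCC(C)(C)[C@@H]3C1
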